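## The problem

Compound 20 is a linear chain of ten polyhydroxylated benzene rings (A to J in the order of its SMILES string) joined only by nine diaryl ether oxygens. It has no stereocentre and no ring other than the benzene rings, so the whole task is regiochemistry and C–O bond formation. Rings A and J are the ends (2,4,6-trihydroxyphenyl and 3,4,5-trihydroxyphenyl). Rings B, D, F and H carry ether oxygens at positions 1 and 4 and hydroxyls at 3 and 5. Rings C, E, G and I carry ether oxygens on the neighbouring carbons 1 and 6 and hydroxyls at 3, 4 and 5, so the pair B–C recurs four times. Every ether oxygen is bound on one side to a carbon with two oxygenated ortho neighbours; this rules out unassisted SNAr and limits metal-mediated couplings to the polarity "crowded phenoxide plus uncrowded electrophile". The twenty-six free hydroxyls, grouped like pyrogallol and hydroxyquinol, are oxidised by air, above all under base, so they must stay masked to the end and be released without base and without oxygen. The feature that opens the key step is the pattern of rings B, D, F, H and J: the ether carbon facing ring A (b1, d1, f1, h1, j1) has a hydrogen on each side and lies para to an oxygenated carbon that sits between two more oxygenated carbons. This is the pattern of syringic acid (B, D, F, H) and gallic acid (J) with a carboxyl carbon where the ether oxygen stands, so each of these five ethers can be read as an aryl ester that has lost its carbonyl group.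

## Retrosynthesis

All twenty-six hydroxyls of 20 are carried as methyl ethers in 19 and released last. Methyl is preferred to benzyl or silyl because it is indifferent to every earlier operation (copper and palladium catalysis with base, hydrogenolysis, hot zerovalent nickel) and because the aromatic building blocks are sold as methyl ethers. The price is a 26-fold Lewis acid dealkylation that must spare the nine diaryl ethers and be worked up without oxygen. Compound 19 has no reactive group and can be purified and stored.

In 19 the five bonds O–b1, O–d1, O–f1, O–h1 and O–j1 are cut and a carbonyl group is placed between each oxygen and its ring carbon, which gives penta-ester 18. Cutting the same oxygens on their other side (at a1, c6, e6, g6, i6) would put the leaving group on a carbon with two oxygenated ortho neighbours. The four remaining ethers (b4–O–c1 and its repeats) lie inside the repeating two-ring unit and are better made once, early. The gain is that 18 is an oligodepside, so every union of building blocks becomes an esterification of an uncrowded aroyl group. The forward reaction must insert zerovalent nickel into five aryl ester C(acyl)–O bonds, extrude the carbonyl group each time and close each ether by reductive elimination, without cleaving aryl methyl or diaryl ethers and without passing aryloxides between chains. Because this exceeds what is documented (single esters, mostly of azinecarboxylic acids), the step is supported from within: nickel is dosed per ester group, the gas is swept out, and partly contracted material is of the same substrate class and can be resubmitted.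

The five ester C–O bonds of 18 are cut one after the other from the ring A end:
- 18 gives acid 16 and phenol 17.
- 16 goes back through benzyl ester 15 to acid 14 and hydroxy ester 7.
- 14 goes back through 13 to acid 12 and 7.
- 12 goes back through 11 to acid 10 and 7.
- 10 goes back through 9 to 7 and acid chloride 8.

Growth from the ring J end lets one bifunctional unit, 7 (free phenol, benzyl-masked carboxyl), serve four times. Growth from the ring A end would need the opposite protection and two more steps. The benzyl ester falls to hydrogenolysis, which aryl esters, diaryl ethers and methyl ethers survive. The forward reactions must acylate a phenol flanked by OMe and OAr with acids of growing size.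

Unit 7 is traced to hydroxy acid 6 by cutting the benzyl ester. Compound 6 is traced to bromo ester 4 by exchanging the c6 hydroxyl for bromine and restoring the methyl ester. In the forward direction hydroxide does both jobs in one flask by way of bromo acid 5. Bromine as placeholder is preferred to bringing the oxygen in with the ring, since no ring C building block with one free hydroxyl among four oxygens is at hand, while c6 is the most electron-rich C–H position of diaryl ether 3.

Compound 4 loses bromine to give 3; the two candidate positions are equivalent and the benzoate ring is deactivated. Compound 3 is cut at the O–c1 bond into methyl syringate 1 and iodide 2. The other cut, at O–b4, would demand substitution at a carbon between two methoxy groups. The chosen cut puts the crowding on the phenoxide only, which copper catalysis tolerates. Both 1 and 2 are purchased, and 3 already holds a complete B–C pair except for one oxygen.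

## Roads not taken

Alternative 1: Ring B of an A–B–C trimer A1 is taken apart into a four-carbon piece, the 4-aryloxy-3-ethoxycyclobutenone A2 (b3 to b6, with the ring C oxygen already on b4), and a two-carbon piece, the aryl ethynyl ether A3 (b1 and b2, with the ring A oxygen on b1).
- Forward key step: heating A2 opens it to a vinylketene, which adds [2+2] to A3 (bonds b3–b2 and b6–b1). Ring opening and 6π closure (bond b3–b4) then give A1 with a free b3 hydroxyl, a Danheiser benzannulation.
- Merits: both ether oxygens of ring B arrive on the partners, so no C–O coupling is needed at the crowded b4. The regiochemistry follows from the polarity of the ynol ether. Each bond-forming event has firmer precedent than step 14, and in this respect the road is ahead.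
- Weak points: it differentiates b3 (OH) from b5 (OEt), which 20 does not need. It makes one B-type ring per annulation, so the decamer would require four or five such thermal events. Each event needs a new ethynyl ether on a crowded phenol terminus and a new cyclobutenone carrying the next pentaoxygenated aryloxy group. A1 also carries three kinds of ether protecting groups.
- Comparison: the chosen plan sets a single four-step unit 7, chain growth by esterification and one operation for all five crowded ethers against the better precedent of this road. The cost is the uncertainty of that one operation.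

Alternative 2: The c1–c6 bond of ring C in trimer phenol A4 is cut; c3 to c6 come from a squarate-derived four-membered ring and c1–c2 from an (E)-2-aryloxyethenyl group, both present in cyclobutenone A5.
- Forward key step: heating A5 opens the four-membered ring to a dienylketene, 6π closure forms c1–c6, and enolisation gives A4 with its only free hydroxyl at c6.
- Merits: the five oxygens of ring C are placed in one event, and the single free hydroxyl appears exactly where the chain continues. Here the road is better than the chosen plan, which spends a bromination and a hydroxylation (steps 2 and 3) on that one oxygen.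
- Weak points: A5 needs a β-aryloxyvinyl metal nucleophile, a class prone to loss of aryloxide, and a tertiary methyl ether where the usual substrates carry a hydroxyl. The product is only a trimer. The crowded ether from c6 to ring D and every later ether would still have to be made by another method.
- Comparison: the chosen plan offers no equally direct entry to the ring C oxygen pattern. It offers instead a solution for the ethers between the repeating units, which this road leaves open.

Alternative 3: Five C–O(H) bonds at c4, e4, g4, i4 and j4 of the partly protected decamer A6 are cut back to the penta-aldehyde A7.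
- Forward key step: a peracid or peroxide Dakin oxidation turns the five formyl groups of A7 into formates by aryl migration, and hydrolysis gives the five phenols of A6. A6 could go straight to global demethylation.
- Merits: the reaction type is thoroughly precedented on electron-rich di-ortho-methoxy benzaldehydes, is mild, and the five sites are independent. As a key step it is far safer than step 14. The formyl groups also activate the para carbons c1, e1, g1, i1 and j1 for SNAr during chain assembly.
- Weak points: the step forms no skeletal bond, so all nine crowded diaryl ethers must already be in A7. The four ethers at b1, d1, f1 and h1 have no para formyl group in A7, so they need separate formyl/oxidation rounds or copper couplings on the growing chain.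
- Comparison: the chosen plan sets five skeletal bonds formed in one operation and a chain built from esters against the reliability of this road. The price is a key step without direct precedent.

Key step: step 14

Remark: 20 has no stereogenic element, so no compound of the route needs a stereodescriptor; ring letters follow the order of the rings in the SMILES string of 20, and ring atoms are numbered from the ether carbon that faces ring A.

## Steps

Step 1
Reactants: 1 methyl syringate (methyl 4-hydroxy-3,5-dimethoxybenzoate); 2 5-iodo-1,2,3-trimethoxybenzene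
Product: 3 methyl 3,5-dimethoxy-4-(3,4,5-trimethoxyphenoxy)benzoate
Conditions: CuI (10 mol %), picolinic acid (20 mol %), K3PO4, DMSO, 90 °C, argon
Reagents that add atoms: none
Why: Ullmann diaryl ether synthesis with monovalent copper and picolinic acid, a catalyst system suited to 2,6-disubstituted phenols; the iodide has two ortho hydrogens, so only the phenoxide is crowded, and the methyl ester is stable to anhydrous K3PO4.

Step 2
Reactants: 3 methyl 3,5-dimethoxy-4-(3,4,5-trimethoxyphenoxy)benzoate
Product: 4 methyl 4-(2-bromo-3,4,5-trimethoxyphenoxy)-3,5-dimethoxybenzoate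
Conditions: NBS (1.0 equiv), MeCN, 0 °C to rt
Reagents that add atoms: N-bromosuccinimide, O=C1CCC(=O)N1Br
Why: Electrophilic aromatic bromination; the two equivalent positions of the ester-free ring are each ortho to the aryloxy oxygen, ortho to one methoxy and para to another, and are far more nucleophilic than the positions of the benzoate ring next to the ester, so one equivalent of reagent should give a single monobromide.

Step 3
Reactants: 4 methyl 4-(2-bromo-3,4,5-trimethoxyphenoxy)-3,5-dimethoxybenzoate
Product: 6 4-(2-hydroxy-3,4,5-trimethoxyphenoxy)-3,5-dimethoxybenzoic acid, via bromo acid 5 (not isolated)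
Conditions: KOH, 1,4-dioxane/H2O, 60 °C; then Pd2(dba)3, tBuXPhos (2-di-tert-butylphosphino-2',4',6'-triisopropylbiphenyl), 100 °C, argon; aq. HCl
Reagents that add atoms: potassium hydroxide, [K+].[OH-]
Why: Ester saponification followed in the same flask by palladium-catalysed hydroxylation of the aryl bromide with hydroxide; the bulky di-tert-butyl biarylphosphine allows oxidative addition and C–O reductive elimination at di-ortho-substituted, electron-rich bromides, and the carboxylate formed first is inert to the catalyst.

Step 4
Reactants: 6 4-(2-hydroxy-3,4,5-trimethoxyphenoxy)-3,5-dimethoxybenzoic acid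
Product: 7 benzyl 4-(2-hydroxy-3,4,5-trimethoxyphenoxy)-3,5-dimethoxybenzoate
Conditions: BnBr (1.05 equiv), KHCO3 (1.1 equiv), DMF, rt
Reagents that add atoms: benzyl bromide, BrCc1ccccc1
Why: Carboxylate O-alkylation; hydrogen carbonate deprotonates the carboxylic acid but not the crowded, far less acidic phenol, so only the benzyl ester should form.

Step 5
Reactants: 7 benzyl 4-(2-hydroxy-3,4,5-trimethoxyphenoxy)-3,5-dimethoxybenzoate; 8 3,4,5-trimethoxybenzoyl chloride
Product: 9 benzyl 3,5-dimethoxy-4-[3,4,5-trimethoxy-2-(3,4,5-trimethoxybenzoyloxy)phenoxy]benzoate (rings H–I–J)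
Conditions: Et3N, DMAP (cat.), CH2Cl2, 0 °C to rt
Reagents that add atoms: none
Why: Acylation of a phenol by an aroyl chloride under nucleophilic catalysis by DMAP; the acylpyridinium ion is reactive enough for a phenol flanked by OMe and OAr, and the benzyl ester is untouched.

Step 6
Reactants: 9 benzyl ester of rings H–I–J
Product: 10 3,5-dimethoxy-4-[3,4,5-trimethoxy-2-(3,4,5-trimethoxybenzoyloxy)phenoxy]benzoic acid (rings H–I–J)
Conditions: H2 (1 atm), 10% Pd/C, EtOAc, rt
Reagents that add atoms: none
Why: Hydrogenolysis of a benzyl ester; aryl esters, diaryl ethers and aryl methyl ethers are not cleaved over Pd/C at ambient pressure.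

Step 7
Reactants: 10 acid of rings H–I–J; 7 benzyl 4-(2-hydroxy-3,4,5-trimethoxyphenoxy)-3,5-dimethoxybenzoate
Product: 11 benzyl ester of rings F–G–H–I–J (carboxyl of 10 esterified by the phenol oxygen of 7)
Conditions: EDC·HCl, DMAP, CH2Cl2, rt
Reagents that add atoms: none
Why: Steglich esterification; the carbodiimide activates the uncrowded aroyl group (two ortho hydrogens) and DMAP passes it to the crowded phenol, conditions under which the aryl ester already present should not exchange at room temperature.

Step 8
Reactants: 11 benzyl ester of rings F–J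
Product: 12 acid of rings F–J (11 with the benzyl ester cleaved to CO2H)
Conditions: H2 (1 atm), 10% Pd/C, EtOAc/THF, rt
Reagents that add atoms: none
Why: Hydrogenolysis of the benzyl ester as in step 6; the two aryl esters are stable.

Step 9
Reactants: 12 acid of rings F–J; 7 benzyl 4-(2-hydroxy-3,4,5-trimethoxyphenoxy)-3,5-dimethoxybenzoate
Product: 13 benzyl ester of rings D–J (carboxyl of 12 esterified by the phenol oxygen of 7)
Conditions: EDC·HCl, DMAP, CH2Cl2, rt
Reagents that add atoms: none
Why: Steglich esterification as in step 7; the reacting carboxyl is the same 3,5-dimethoxy-4-aryloxybenzoic acid terminus, so its reactivity should not depend on chain length.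

Step 10
Reactants: 13 benzyl ester of rings D–J
Product: 14 acid of rings D–J (13 with the benzyl ester cleaved to CO2H)
Conditions: H2 (1 atm), 10% Pd/C, EtOAc/THF, rt
Reagents that add atoms: none
Why: Hydrogenolysis of the benzyl ester as in step 6.

Step 11
Reactants: 14 acid of rings D–J; 7 benzyl 4-(2-hydroxy-3,4,5-trimethoxyphenoxy)-3,5-dimethoxybenzoate
Product: 15 benzyl ester of rings B–J (carboxyl of 14 esterified by the phenol oxygen of 7)
Conditions: EDC·HCl, DMAP, CH2Cl2, rt
Reagents that add atoms: none
Why: Steglich esterification as in step 7.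

Step 12
Reactants: 15 benzyl ester of rings B–J
Product: 16 acid of rings B–J (15 with the benzyl ester cleaved to CO2H)
Conditions: H2 (1 atm), 10% Pd/C, EtOAc/THF, rt
Reagents that add atoms: none
Why: Hydrogenolysis of the benzyl ester as in step 6.

Step 13
Reactants: 16 acid of rings B–J; 17 2,4,6-trimethoxyphenol
Product: 18 penta-ester of rings A–J (2,4,6-trimethoxyphenyl ester of 16; rings A, C, E, G and I acylated through oxygen by the carboxyl carbons on b1, d1, f1, h1 and j1; twenty-six methyl ethers)
Conditions: EDC·HCl, DMAP, CH2Cl2, rt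
Reagents that add atoms: none
Why: Steglich esterification of the last free carboxyl with the di-ortho-methoxy phenol of ring A, the same type of union as in steps 7, 9 and 11.

Step 14
Reactants: 18 penta-ester of rings A–J
Product: 19 hexacosa-O-methyl decamer (20 with every hydroxyl as a methyl ether; nine diaryl ether bonds)
Conditions: Ni(cod)2 (20 mol % per ester group), 3,4-bis(dicyclohexylphosphino)thiophene (40 mol % per ester group), K3PO4, m-xylene, 140 °C, argon sweep
Reagents that add atoms: none
Why: Proposed new method: each aryl ester should undergo oxidative addition of zerovalent nickel, ligated by the chelating electron-rich diphosphine, into its C(acyl)–O bond to give an aroyl aryloxide complex of divalent nickel; the carbonyl group deinserts and leaves as carbon monoxide, and C–O reductive elimination from the aryl nickel aryloxide forms the ether bonds O–b1, O–d1, O–f1, O–h1 and O–j1 and returns zerovalent nickel. The closest known reaction type is the nickel- or palladium-catalysed decarbonylative etherification of single aryl esters with this diphosphine and K3PO4, documented mainly for azinecarboxylates, supported by the wider family of decarbonylative couplings of phenyl benzoates, which show that insertion and carbonyl loss are feasible for plain aroyl groups; new here are the non-azine aroyl partner, the di-ortho-oxygenated aryloxide and the five-fold use in one molecule. No ring is closed and no stereocentre is formed. Each aroyl carbon has two ortho hydrogens and its ring is inductively electron-poor at the ipso carbon (two meta methoxy groups and a twisted para aryloxy group), which should favour both insertion and reductive elimination, while the crowded partner is the aryloxide already on nickel, so no external nucleophile has to approach a congested carbon. The step needs C(acyl)–O insertion in preference to C(aryl)–O insertion at the ester, aryl–OMe or diaryl ether bonds; the chelating diphosphine, the two ortho substituents on every phenolic ring and the absence of any hydride or organometallic partner should secure this. It also needs each aryloxide to stay on the nickel that released it, which the chelate and the non-polar solvent are meant to favour. Nickel is charged per ester group and carbon monoxide is swept out so that nickel carbonyl species do not stall the later events, and partly contracted material can be resubmitted.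

Step 15
Reactants: 19 hexacosa-O-methyl decamer
Product: 20 target decamer CNP0255890.0 (rings A–J joined by nine ether oxygens, twenty-six free hydroxyls)
Conditions: BBr3 (excess), CH2Cl2, −78 °C to rt, argon; then MeOH, degassed H2O
Reagents that add atoms: none
Why: Lewis acid cleavage of aryl methyl ethers by BBr3 (bromide attacks the methyl group of the boron-bound ether); diaryl ethers have no alkyl carbon to attack and are retained, and acidic, oxygen-free work-up protects the polyphenol.

## Compound list

1 | methyl syringate (methyl 4-hydroxy-3,5-dimethoxybenzoate) | COC(=O)c1cc(OC)c(O)c(OC)c1 | starting material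
2 | 5-iodo-1,2,3-trimethoxybenzene | COc1cc(I)cc(OC)c1OC | starting material
3 | methyl 3,5-dimethoxy-4-(3,4,5-trimethoxyphenoxy)benzoate | COC(=O)c1cc(OC)c(Oc2cc(OC)c(OC)c(OC)c2)c(OC)c1 | intermediate
4 | methyl 4-(2-bromo-3,4,5-trimethoxyphenoxy)-3,5-dimethoxybenzoate | COC(=O)c1cc(OC)c(Oc2cc(OC)c(OC)c(OC)c2Br)c(OC)c1 | intermediate
5 | 4-(2-bromo-3,4,5-trimethoxyphenoxy)-3,5-dimethoxybenzoic acid (present as its potassium salt, not isolated) | OC(=O)c1cc(OC)c(Oc2cc(OC)c(OC)c(OC)c2Br)c(OC)c1 | intermediate
6 | 4-(2-hydroxy-3,4,5-trimethoxyphenoxy)-3,5-dimethoxybenzoic acid | OC(=O)c1cc(OC)c(Oc2cc(OC)c(OC)c(OC)c2O)c(OC)c1 | intermediate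
7 | benzyl 4-(2-hydroxy-3,4,5-trimethoxyphenoxy)-3,5-dimethoxybenzoate | O=C(OCc1ccccc1)c1cc(OC)c(Oc2cc(OC)c(OC)c(OC)c2O)c(OC)c1 | intermediate
8 | 3,4,5-trimethoxybenzoyl chloride | COc1cc(C(=O)Cl)cc(OC)c1OC | starting material
9 | benzyl 3,5-dimethoxy-4-[3,4,5-trimethoxy-2-(3,4,5-trimethoxybenzoyloxy)phenoxy]benzoate (rings H–I–J) | O=C(OCc1ccccc1)c1cc(OC)c(Oc2cc(OC)c(OC)c(OC)c2OC(=O)c2cc(OC)c(OC)c(OC)c2)c(OC)c1 | intermediate
10 | 3,5-dimethoxy-4-[3,4,5-trimethoxy-2-(3,4,5-trimethoxybenzoyloxy)phenoxy]benzoic acid (rings H–I–J) | OC(=O)c1cc(OC)c(Oc2cc(OC)c(OC)c(OC)c2OC(=O)c2cc(OC)c(OC)c(OC)c2)c(OC)c1 | intermediate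
11 | benzyl ester of rings F–J (carboxyl of 10 esterified by the phenol oxygen of 7) | O=C(OCc1ccccc1)c1cc(OC)c(Oc2cc(OC)c(OC)c(OC)c2OC(=O)c2cc(OC)c(Oc3cc(OC)c(OC)c(OC)c3OC(=O)c3cc(OC)c(OC)c(OC)c3)c(OC)c2)c(OC)c1 | intermediate
12 | acid of rings F–J | OC(=O)c1cc(OC)c(Oc2cc(OC)c(OC)c(OC)c2OC(=O)c2cc(OC)c(Oc3cc(OC)c(OC)c(OC)c3OC(=O)c3cc(OC)c(OC)c(OC)c3)c(OC)c2)c(OC)c1 | intermediate
13 | benzyl ester of rings D–J (carboxyl of 12 esterified by the phenol oxygen of 7) | O=C(OCc1ccccc1)c1cc(OC)c(Oc2cc(OC)c(OC)c(OC)c2OC(=O)c2cc(OC)c(Oc3cc(OC)c(OC)c(OC)c3OC(=O)c3cc(OC)c(Oc4cc(OC)c(OC)c(OC)c4OC(=O)c4cc(OC)c(OC)c(OC)c4)c(OC)c3)c(OC)c2)c(OC)c1 | intermediate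
14 | acid of rings D–J | OC(=O)c1cc(OC)c(Oc2cc(OC)c(OC)c(OC)c2OC(=O)c2cc(OC)c(Oc3cc(OC)c(OC)c(OC)c3OC(=O)c3cc(OC)c(Oc4cc(OC)c(OC)c(OC)c4OC(=O)c4cc(OC)c(OC)c(OC)c4)c(OC)c3)c(OC)c2)c(OC)c1 | intermediate
15 | benzyl ester of rings B–J (carboxyl of 14 esterified by the phenol oxygen of 7) | O=C(OCc1ccccc1)c1cc(OC)c(Oc2cc(OC)c(OC)c(OC)c2OC(=O)c2cc(OC)c(Oc3cc(OC)c(OC)c(OC)c3OC(=O)c3cc(OC)c(Oc4cc(OC)c(OC)c(OC)c4OC(=O)c4cc(OC)c(Oc5cc(OC)c(OC)c(OC)c5OC(=O)c5cc(OC)c(OC)c(OC)c5)c(OC)c4)c(OC)c3)c(OC)c2)c(OC)c1 | intermediate
16 | acid of rings B–J | OC(=O)c1cc(OC)c(Oc2cc(OC)c(OC)c(OC)c2OC(=O)c2cc(OC)c(Oc3cc(OC)c(OC)c(OC)c3OC(=O)c3cc(OC)c(Oc4cc(OC)c(OC)c(OC)c4OC(=O)c4cc(OC)c(Oc5cc(OC)c(OC)c(OC)c5OC(=O)c5cc(OC)c(OC)c(OC)c5)c(OC)c4)c(OC)c3)c(OC)c2)c(OC)c1 | intermediate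
17 | 2,4,6-trimethoxyphenol | COc1cc(OC)c(O)c(OC)c1 | starting material
18 | penta-ester of rings A–J (2,4,6-trimethoxyphenyl ester of 16) | COc1cc(OC)c(OC(=O)c2cc(OC)c(Oc3cc(OC)c(OC)c(OC)c3OC(=O)c3cc(OC)c(Oc4cc(OC)c(OC)c(OC)c4OC(=O)c4cc(OC)c(Oc5cc(OC)c(OC)c(OC)c5OC(=O)c5cc(OC)c(Oc6cc(OC)c(OC)c(OC)c6OC(=O)c6cc(OC)c(OC)c(OC)c6)c(OC)c5)c(OC)c4)c(OC)c3)c(OC)c2)c(OC)c1 | intermediate
19 | hexacosa-O-methyl decamer (permethyl ether of 20) | COc1cc(OC)c(Oc2cc(OC)c(Oc3cc(OC)c(OC)c(OC)c3Oc3cc(OC)c(Oc4cc(OC)c(OC)c(OC)c4Oc4cc(OC)c(Oc5cc(OC)c(OC)c(OC)c5Oc5cc(OC)c(Oc6cc(OC)c(OC)c(OC)c6Oc6cc(OC)c(OC)c(OC)c6)c(OC)c5)c(OC)c4)c(OC)c3)c(OC)c2)c(OC)c1 | intermediate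
20 | CNP0255890.0, decamer of rings A–J with twenty-six free hydroxyls | Oc1cc(O)c(Oc2cc(O)c(Oc3cc(O)c(O)c(O)c3Oc3cc(O)c(Oc4cc(O)c(O)c(O)c4Oc4cc(O)c(Oc5cc(O)c(O)c(O)c5Oc5cc(O)c(Oc6cc(O)c(O)c(O)c6Oc6cc(O)c(O)c(O)c6)c(O)c5)c(O)c4)c(O)c3)c(O)c2)c(O)c1 | target

## Step count and risks

Total step count: 15. Longest linear sequence: 15 steps (1 to 20 through steps 1–15; unit 7 is made once and used in steps 5, 7, 9 and 11).

Least certain steps:

Step 14 (key step, proposed new method). What may go wrong:
- stalling after one or two contractions because carbon monoxide binds zerovalent nickel;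
- slow C–O reductive elimination from a nickel aryloxide whose ortho methoxy groups can chelate the metal;
- hydrodecarbonylation by adventitious proton sources;
- transfer of aryloxides between nickel centres, which scrambles chain lengths.

Five events multiply each shortfall. The fallback uses known chemistry only, sets out from 17 and 2, and returns at 19:
- Commercial 4-bromo-2,6-dimethoxyphenol is O-arylated with (3,4,5-trimethoxyphenyl)boronic acid (Cu(OAc)2, pyridine, 4 Å sieves, CH2Cl2, air; Chan–Lam coupling, which leaves the aryl bromide alone) to give 5-bromo-1,3-dimethoxy-2-(3,4,5-trimethoxyphenoxy)benzene F1.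
- NBS brominates the trimethoxyphenoxy ring as in step 2 to give 5-bromo-2-(2-bromo-3,4,5-trimethoxyphenoxy)-1,3-dimethoxybenzene F2.
- Ullmann coupling of 17 with F2 under the conditions of step 1 should occur only at the bromide flanked by two hydrogens and give the A–B–C bromide F3.
- Palladium-catalysed hydroxylation as in step 3 converts the crowded bromide into the A–B–C phenol F4.
- Three more rounds of coupling with F2 and hydroxylation lead through the pentamer bromide F5, the pentamer phenol F6, the heptamer bromide F7, the heptamer phenol F8, the nonamer bromide F9 and the nonamer phenol F10.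
- A last Ullmann coupling of F10 with 2 gives 19.

Every ether is then made in the polarity crowded phenoxide plus uncrowded halide, at the cost of eleven steps in place of the depside assembly and step 14.

Step 1. What may go wrong: sluggish coupling of the weakly nucleophilic, doubly ortho-substituted phenoxide, so that reduction of the iodide and hydrolysis of the methyl ester compete. The fallback sets out from 1 and returns at 3:
- SNAr of 1 on 4-fluoro-2,6-dimethoxybenzaldehyde (COc1cc(F)cc(OC)c1C=O; Cs2CO3, DMSO, 120 °C) gives methyl 4-(4-formyl-3,5-dimethoxyphenoxy)-3,5-dimethoxybenzoate F11.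
- Dakin oxidation with mCPBA gives the aryl formate methyl 4-(4-formyloxy-3,5-dimethoxyphenoxy)-3,5-dimethoxybenzoate F12.
- Methanolysis with K2CO3 gives methyl 4-(4-hydroxy-3,5-dimethoxyphenoxy)-3,5-dimethoxybenzoate F13.
- Methylation with MeI and K2CO3 gives 3.

Step 3. What may go wrong: slow oxidative addition at the bromide between two oxygen substituents, so that hydrodebromination or arylation of the product phenoxide takes over. The fallback sets out from 3 and returns at 6:
- Vilsmeier–Haack formylation (POCl3, DMF) at the position that step 2 brominates gives methyl 4-(2-formyl-3,4,5-trimethoxyphenoxy)-3,5-dimethoxybenzoate F14.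
- Dakin oxidation with mCPBA gives the formate methyl 4-(2-formyloxy-3,4,5-trimethoxyphenoxy)-3,5-dimethoxybenzoate F15.
- Methanolysis gives methyl 4-(2-hydroxy-3,4,5-trimethoxyphenoxy)-3,5-dimethoxybenzoate F16.
- Saponification with LiOH gives 6.

Step 7 (and likewise steps 9, 11 and 13). What may go wrong: slow acylation of the crowded phenol, so that the activated acid rearranges to an unreactive N-acylurea, or DMAP-mediated acyl exchange among the aryl esters already present. The fallback sets out from 10 and returns at 11. Acid 10 is converted with oxalyl chloride and catalytic DMF into the isolated acid chloride 3,5-dimethoxy-4-[3,4,5-trimethoxy-2-(3,4,5-trimethoxybenzoyloxy)phenoxy]benzoyl chloride F17. F17 is coupled with 7 as in step 5 (Et3N, catalytic DMAP, 0 °C). The same change serves for acids 12, 14 and 16.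

Step 15. What may go wrong: incomplete cleavage of some of the twenty-six methyl ethers when partly dealkylated borates leave solution, and air oxidation of the pyrogallol-type rings during isolation, so that the polar product cannot be purified. The fallback sets out from 19 and returns at 20. The crude product of the BBr3 reaction is peracetylated (Ac2O, pyridine) to the hexacosaacetate of the decamer F18. F18 can be chromatographed on silica and separated from under-dealkylated material. It is then deacetylated by acid-catalysed methanolysis (HCl in degassed MeOH) to 20.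

## Further compounds

F1 | step 14 | 5-bromo-1,3-dimethoxy-2-(3,4,5-trimethoxyphenoxy)benzene | COc1cc(Br)cc(OC)c1Oc1cc(OC)c(OC)c(OC)c1
F2 | step 14 | 5-bromo-2-(2-bromo-3,4,5-trimethoxyphenoxy)-1,3-dimethoxybenzene | COc1cc(Br)cc(OC)c1Oc1cc(OC)c(OC)c(OC)c1Br
F3 | step 14 | A–B–C bromide (permethylated trimer, Br at c6) | COc1cc(OC)c(Oc2cc(OC)c(Oc3cc(OC)c(OC)c(OC)c3Br)c(OC)c2)c(OC)c1
F4 | step 14 | A–B–C phenol (permethylated trimer, OH at c6) | COc1cc(OC)c(Oc2cc(OC)c(Oc3cc(OC)c(OC)c(OC)c3O)c(OC)c2)c(OC)c1
F5 | step 14 | pentamer bromide (rings A–E, Br at e6) | COc1cc(OC)c(Oc2cc(OC)c(Oc3cc(OC)c(OC)c(OC)c3Oc3cc(OC)c(Oc4cc(OC)c(OC)c(OC)c4Br)c(OC)c3)c(OC)c2)c(OC)c1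
F6 | step 14 | pentamer phenol (rings A–E, OH at e6) | COc1cc(OC)c(Oc2cc(OC)c(Oc3cc(OC)c(OC)c(OC)c3Oc3cc(OC)c(Oc4cc(OC)c(OC)c(OC)c4O)c(OC)c3)c(OC)c2)c(OC)c1
F7 | step 14 | heptamer bromide (rings A–G, Br at g6) | COc1cc(OC)c(Oc2cc(OC)c(Oc3cc(OC)c(OC)c(OC)c3Oc3cc(OC)c(Oc4cc(OC)c(OC)c(OC)c4Oc4cc(OC)c(Oc5cc(OC)c(OC)c(OC)c5Br)c(OC)c4)c(OC)c3)c(OC)c2)c(OC)c1
F8 | step 14 | heptamer phenol (rings A–G, OH at g6) | COc1cc(OC)c(Oc2cc(OC)c(Oc3cc(OC)c(OC)c(OC)c3Oc3cc(OC)c(Oc4cc(OC)c(OC)c(OC)c4Oc4cc(OC)c(Oc5cc(OC)c(OC)c(OC)c5O)c(OC)c4)c(OC)c3)c(OC)c2)c(OC)c1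
F9 | step 14 | nonamer bromide (rings A–I, Br at i6) | COc1cc(OC)c(Oc2cc(OC)c(Oc3cc(OC)c(OC)c(OC)c3Oc3cc(OC)c(Oc4cc(OC)c(OC)c(OC)c4Oc4cc(OC)c(Oc5cc(OC)c(OC)c(OC)c5Oc5cc(OC)c(Oc6cc(OC)c(OC)c(OC)c6Br)c(OC)c5)c(OC)c4)c(OC)c3)c(OC)c2)c(OC)c1
F10 | step 14 | nonamer phenol (rings A–I, OH at i6) | COc1cc(OC)c(Oc2cc(OC)c(Oc3cc(OC)c(OC)c(OC)c3Oc3cc(OC)c(Oc4cc(OC)c(OC)c(OC)c4Oc4cc(OC)c(Oc5cc(OC)c(OC)c(OC)c5Oc5cc(OC)c(Oc6cc(OC)c(OC)c(OC)c6O)c(OC)c5)c(OC)c4)c(OC)c3)c(OC)c2)c(OC)c1
F11 | step 1 | methyl 4-(4-formyl-3,5-dimethoxyphenoxy)-3,5-dimethoxybenzoate | COC(=O)c1cc(OC)c(Oc2cc(OC)c(C=O)c(OC)c2)c(OC)c1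
F12 | step 1 | methyl 4-(4-formyloxy-3,5-dimethoxyphenoxy)-3,5-dimethoxybenzoate | COC(=O)c1cc(OC)c(Oc2cc(OC)c(OC=O)c(OC)c2)c(OC)c1
F13 | step 1 | methyl 4-(4-hydroxy-3,5-dimethoxyphenoxy)-3,5-dimethoxybenzoate | COC(=O)c1cc(OC)c(Oc2cc(OC)c(O)c(OC)c2)c(OC)c1
F14 | step 3 | methyl 4-(2-formyl-3,4,5-trimethoxyphenoxy)-3,5-dimethoxybenzoate | COC(=O)c1cc(OC)c(Oc2cc(OC)c(OC)c(OC)c2C=O)c(OC)c1
F15 | step 3 | methyl 4-(2-formyloxy-3,4,5-trimethoxyphenoxy)-3,5-dimethoxybenzoate | COC(=O)c1cc(OC)c(Oc2cc(OC)c(OC)c(OC)c2OC=O)c(OC)c1
F16 | step 3 | methyl 4-(2-hydroxy-3,4,5-trimethoxyphenoxy)-3,5-dimethoxybenzoate | COC(=O)c1cc(OC)c(Oc2cc(OC)c(OC)c(OC)c2O)c(OC)c1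
F17 | step 7 | 3,5-dimethoxy-4-[3,4,5-trimethoxy-2-(3,4,5-trimethoxybenzoyloxy)phenoxy]benzoyl chloride | ClC(=O)c1cc(OC)c(Oc2cc(OC)c(OC)c(OC)c2OC(=O)c2cc(OC)c(OC)c(OC)c2)c(OC)c1
F18 | step 15 | hexacosaacetate of the decamer (20 with every hydroxyl as acetate) | CC(=O)Oc1cc(OC(C)=O)c(Oc2cc(OC(C)=O)c(Oc3cc(OC(C)=O)c(OC(C)=O)c(OC(C)=O)c3Oc3cc(OC(C)=O)c(Oc4cc(OC(C)=O)c(OC(C)=O)c(OC(C)=O)c4Oc4cc(OC(C)=O)c(Oc5cc(OC(C)=O)c(OC(C)=O)c(OC(C)=O)c5Oc5cc(OC(C)=O)c(Oc6cc(OC(C)=O)c(OC(C)=O)c(OC(C)=O)c6Oc6cc(OC(C)=O)c(OC(C)=O)c(OC(C)=O)c6)c(OC(C)=O)c5)c(OC(C)=O)c4)c(OC(C)=O)c3)c(OC(C)=O)c2)c(OC(C)=O)c1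
A1 | alternative 1 | A–B–C trimer with free b3 hydroxyl, b5 ethyl ether and c6 benzyl ether | COc1cc(OC)c(Oc2cc(O)c(Oc3cc(OC)c(OC)c(OC)c3OCc3ccccc3)c(OCC)c2)c(OC)c1
A2 | alternative 1 | 4-(2-benzyloxy-3,4,5-trimethoxyphenoxy)-3-ethoxycyclobut-2-en-1-one | O=C1C=C(OCC)C1Oc1cc(OC)c(OC)c(OC)c1OCc1ccccc1
A3 | alternative 1 | 2-(ethynyloxy)-1,3,5-trimethoxybenzene | C#COc1c(OC)cc(OC)cc1OC
A4 | alternative 2 | A–B–C trimer with free c6 hydroxyl | COc1cc(OC)c(Oc2cc(OC)c(Oc3cc(OC)c(OC)c(OC)c3O)c(OC)c2)c(OC)c1
A5 | alternative 2 | 4-{(E)-2-[2,6-dimethoxy-4-(2,4,6-trimethoxyphenoxy)phenoxy]ethenyl}-2,3,4-trimethoxycyclobut-2-en-1-one | COC1=C(OC)C(OC)(/C=C/Oc2c(OC)cc(Oc3c(OC)cc(OC)cc3OC)cc2OC)C1=O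
A6 | alternative 3 | decamer with free hydroxyls at c4, e4, g4, i4 and j4 and all other hydroxyls as methyl ethers | COc1cc(OC)c(Oc2cc(OC)c(Oc3cc(OC)c(O)c(OC)c3Oc3cc(OC)c(Oc4cc(OC)c(O)c(OC)c4Oc4cc(OC)c(Oc5cc(OC)c(O)c(OC)c5Oc5cc(OC)c(Oc6cc(OC)c(O)c(OC)c6Oc6cc(OC)c(O)c(OC)c6)c(OC)c5)c(OC)c4)c(OC)c3)c(OC)c2)c(OC)c1
A7 | alternative 3 | decamer with formyl groups at c4, e4, g4, i4 and j4 and all other hydroxyls as methyl ethers | COc1cc(OC)c(Oc2cc(OC)c(Oc3cc(OC)c(C=O)c(OC)c3Oc3cc(OC)c(Oc4cc(OC)c(C=O)c(OC)c4Oc4cc(OC)c(Oc5cc(OC)c(C=O)c(OC)c5Oc5cc(OC)c(Oc6cc(OC)c(C=O)c(OC)c6Oc6cc(OC)c(C=O)c(OC)c6)c(OC)c5)c(OC)c4)c(OC)c3)c(OC)c2)c(OC)c1
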